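**Retrosynthetic overview**

1. Eudesmane numbering is used throughout (ring A = C1–C5 + C10, ring B = C5–C10, C14 = methyl on C10, C15 on C4, C11–C13 on C7). The target is traced back to the 15-alcohol 14: the (Z)-p-coumarate is built on the C15 oxygen by phosphonoacetate acylation and Still–Gennari olefination, and the acrylic acid is made last from the isopropenyl group by allylic oxidation at C12.
2. 14 ⇒ enal 13 ⇒ aldol 11, the product of a radical–polar crossover bicyclisation of the acyclic cesium oxalate 9. A tertiary C10 radical closes ring B (C5–C10) onto the C15 enal, and the resulting C4 enolate closes ring A (C3–C4) onto the C3 aldehyde: ring B first, ring A second, in one flask.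
3. Enabling feature: C10 is the all-carbon quaternary atom shared by both rings. It lies four carbons (C9–C8–C7–C6) from C5 and two carbons (C1–C2) from C3, and C4 carries the oxidised carbon C15. A C10 radical/C3 carbonyl pair can therefore add across C5=C4 of a C15 enal and leave the oxidation level needed for the C3=C4 double bond.
4. 9 ⇒ keto-aldehyde 2 from (R)-limonene oxide 1. Its aldehyde carbon is C5, its methyl ketone is C10/C14, and its stereocentre is C7 with the isopropenyl group in place. C4/C15 come from a Wittig reaction and C1–C3 from a Grignard addition.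
5. C5 and C10 are both relayed from C7 in the key step; no other stereocentre survives into the target.

Key step: step 7

Assumption: commercial (+)-limonene oxide derived from (R)-limonene is used as its cis/trans mixture; both isomers converge in step 1.
Remark: 6–9 are mixtures of both configurations at the carbinol carbon C10 (it becomes a planar radical in step 7), and 4, 6 and 7 are mixtures of alkene isomers (they converge to the E enal in step 5).

**Step 1**
Reactants: 1 (4R)-limonene 1,2-oxide (cis/trans mixture)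
Product: 2 (3R)-6-oxo-3-(prop-1-en-2-yl)heptanal
Conditions: H5IO6, THF/H2O, 0 °C to rt
Reagents that add atoms: water, O
Why: Epoxide hydration followed by periodate glycol cleavage opens the ring between C5 and C10 and leaves the isopropenyl group and the C7 stereocentre untouched, since no bond to C7 changes.

**Step 2**
Reactants: 2 (3R)-6-oxo-3-(prop-1-en-2-yl)heptanal; 3 (1,3-dioxolan-2-ylmethyl)triphenylphosphonium bromide
Product: 4 (5R)-8-(1,3-dioxolan-2-yl)-5-(prop-1-en-2-yl)oct-7-en-2-one (Z/E mixture)
Conditions: 3, t-BuOK, THF, 0 °C; then 2, −78 °C to rt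
Reagents that add atoms: none
Why: The Wittig olefination with the acetal ylide should take the aldehyde in preference to the methyl ketone and installs C4 and C15 as a masked enal, whose geometry does not matter because step 5 gives the E enal.

**Step 3**
Reactants: 4 (5R)-8-(1,3-dioxolan-2-yl)-5-(prop-1-en-2-yl)oct-7-en-2-one; 5 2-(2-bromoethyl)-1,3-dioxolane
Product: 6 (6R)-1,9-bis(1,3-dioxolan-2-yl)-3-methyl-6-(prop-1-en-2-yl)non-8-en-3-ol (both carbinol epimers)
Conditions: 5, Mg, THF, rt; then 4, −78 to 0 °C; aq. NH4Cl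
Reagents that add atoms: none
Why: Grignard 1,2-addition to the methyl ketone builds C10 with its methyl group, the C1–C3 arm and a hydroxyl handle; the new carbinol centre forms as both epimers, which is harmless because it becomes planar in step 7.

**Step 4**
Reactants: 6 (6R)-1,9-bis(1,3-dioxolan-2-yl)-3-methyl-6-(prop-1-en-2-yl)non-8-en-3-ol
Product: 7 methyl (6R)-1,9-bis(1,3-dioxolan-2-yl)-3-methyl-6-(prop-1-en-2-yl)non-8-en-3-yl oxalate
Conditions: ClC(O)CO2Me, Et3N, DMAP (cat.), CH2Cl2, 0 °C to rt
Reagents that add atoms: methyl chlorooxoacetate, COC(=O)C(=O)Cl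
Why: DMAP-catalysed acylation of the tertiary alcohol with the acid chloride gives the mixed oxalate diester, the established precursor of tertiary alkyl radicals.

**Step 5**
Reactants: 7 methyl (6R)-1,9-bis(1,3-dioxolan-2-yl)-3-methyl-6-(prop-1-en-2-yl)non-8-en-3-yl oxalate
Product: 8 methyl (2E,5R)-8-methyl-1,11-dioxo-5-(prop-1-en-2-yl)undec-2-en-8-yl oxalate
Conditions: TsOH·H2O (cat.), acetone/H2O, rt
Reagents that add atoms: water, O
Why: Acid-catalysed acetal hydrolysis frees the C3 aldehyde and the C15 enal (which equilibrates to the E isomer), while the tertiary oxalate diester should tolerate dilute acid at room temperature.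

**Step 6**
Reactants: 8 methyl (2E,5R)-8-methyl-1,11-dioxo-5-(prop-1-en-2-yl)undec-2-en-8-yl oxalate
Product: 9 cesium 2-{[(2E,5R)-8-methyl-1,11-dioxo-5-(prop-1-en-2-yl)undec-2-en-8-yl]oxy}-2-oxoacetate (used as the dried crude salt)
Conditions: CsOH (1.0 equiv, aq.), THF, 0 °C, 10 min; concentrate
Reagents that add atoms: cesium hydroxide, [Cs+].[OH-]
Why: Saponification of the unhindered, activated methyl ester of the oxalate by one equivalent of hydroxide should be complete within minutes, well before aldol chemistry of the aldehydes, and gives the oxidisable carboxylate.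

**Step 7**
Reactants: 9 cesium 2-{[(2E,5R)-8-methyl-1,11-dioxo-5-(prop-1-en-2-yl)undec-2-en-8-yl]oxy}-2-oxoacetate
Product: 11 (5S,7R,10S)-3-hydroxyeudesm-11(13)-en-15-al as a mixture of C3/C4 epimers, via cesium enolate 10 (not isolated)
Conditions: [Ir(dF(CF3)ppy)2(dtbbpy)]PF6 (2 mol%), DME/DMF (3:1, 5 mM), H2O (2 equiv), blue LEDs, 60 °C, degassed
Reagents that add atoms: none
Why: Proposed new method: the photoexcited trivalent iridium complex oxidises the oxalate carboxylate of 9, loss of two CO2 gives the tertiary C10 radical, which adds 6-exo-trig to C5 of the E enal (ring B), and the divalent iridium complex formed in the first event reduces the resulting C4 α-formyl radical to cesium enolate 10, which adds to the C3 aldehyde in a 6-(enolexo)-exo-trig aldol closure (ring A), so that C5–C10 and C3–C4 form in one redox-neutral operation and the enolate can only arise at C4. The closest known reactions are the oxalate-based photoredox Giese addition of tertiary radicals, which ends with protonation of the enolate, and the iron hydride-initiated radical conjugate addition–aldol annulation of carbonyl-bearing alkenes with enals; new here is the aldol termination under the oxalate conditions, chosen because hydrogen-atom-transfer initiation would also consume the isopropenyl group. C5 is set by C7 through a chair transition state for the radical addition in which the isopropenyl group and the enal are both equatorial (1,3-cis). C10 is set in the same transition state by the preference of the longer 3-oxopropyl arm over the methyl group for the equatorial site, which puts the methyl axial and leads to the trans-decalin after aldol closure; C3 and C4 form as a mixture that step 8 erases. The step needs the nucleophilic C10 radical to choose the electron-poor enal over the isopropenyl alkene (secured by polarity matching and the 6-exo geometry), aldol closure to outrun protonation of 10 (secured by the six-membered transition state and the small amount of water), and face selectivity at C10, which rests only on the size difference of the two arms, should be modest and is the least secure element.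

**Step 8**
Reactants: 11 (5S,7R,10S)-3-hydroxyeudesm-11(13)-en-15-al
Product: 13 (5R,7R,10R)-eudesma-3,11(13)-dien-15-al, via mesylate 12 (not isolated)
Conditions: MsCl, Et3N, CH2Cl2, 0 °C to rt
Reagents that add atoms: none
Why: Mesylation of the β-hydroxyl and E1cB elimination (aldol dehydration) can only give the conjugated C3=C4 enal and removes the unselective C3 and C4 centres.

**Step 9**
Reactants: 13 (5R,7R,10R)-eudesma-3,11(13)-dien-15-al
Product: 14 (5R,7R,10R)-eudesma-3,11(13)-dien-15-ol
Conditions: NaBH4, CeCl3·7H2O, MeOH, 0 °C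
Reagents that add atoms: none
Why: Luche reduction delivers hydride 1,2 to the enal and leaves the isolated alkenes alone.

**Step 10**
Reactants: 15 methyl 2-[bis(2,2,2-trifluoroethoxy)phosphoryl]acetate
Product: 16 2-[bis(2,2,2-trifluoroethoxy)phosphoryl]acetic acid
Conditions: LiOH·H2O (1.0 equiv), THF/H2O, 0 °C; then 1 M HCl
Reagents that add atoms: lithium hydroxide, [Li+].[OH-]
Why: Ester saponification with one equivalent of hydroxide at low temperature should cleave the activated carboxylic methyl ester faster than the phosphonate esters.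

**Step 11**
Reactants: 14 (5R,7R,10R)-eudesma-3,11(13)-dien-15-ol; 16 2-[bis(2,2,2-trifluoroethoxy)phosphoryl]acetic acid
Product: 17 (5R,7R,10R)-eudesma-3,11(13)-dien-15-yl 2-[bis(2,2,2-trifluoroethoxy)phosphoryl]acetate
Conditions: DCC, DMAP (cat.), CH2Cl2, 0 °C to rt
Reagents that add atoms: none
Why: Steglich esterification of the unhindered primary allylic alcohol with the phosphonoacetic acid.

**Step 12**
Reactants: 17 (5R,7R,10R)-eudesma-3,11(13)-dien-15-yl 2-[bis(2,2,2-trifluoroethoxy)phosphoryl]acetate; 18 4-[(tert-butyldimethylsilyl)oxy]benzaldehyde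
Product: 19 (5R,7R,10R)-eudesma-3,11(13)-dien-15-yl (2Z)-3-{4-[(tert-butyldimethylsilyl)oxy]phenyl}prop-2-enoate
Conditions: KN(SiMe3)2, 18-crown-6, THF, −78 °C; then 18; dark
Reagents that add atoms: none
Why: In the Still–Gennari variant of the Horner–Wadsworth–Emmons olefination the electron-poor bis(trifluoroethyl) phosphonate with a dissociated potassium counter-ion eliminates from the kinetically formed adduct and should give the Z enoate.

**Step 13**
Reactants: 19 (5R,7R,10R)-eudesma-3,11(13)-dien-15-yl (2Z)-3-{4-[(tert-butyldimethylsilyl)oxy]phenyl}prop-2-enoate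
Product: 21 (5R,7R,10R)-12-oxoeudesma-3,11(13)-dien-15-yl (2Z)-3-{4-[(tert-butyldimethylsilyl)oxy]phenyl}prop-2-enoate, via allylic alcohol 20 (not isolated)
Conditions: SeO2 (0.5 equiv), t-BuOOH, salicylic acid (cat.), CH2Cl2, rt, dark; filter; then MnO2, CH2Cl2, rt
Reagents that add atoms: tert-butyl hydroperoxide, CC(C)(C)OO (oxygen delivered through catalytic selenium dioxide, O=[Se]=O)
Why: Selenium dioxide allylic oxidation (ene reaction, then [2,3]-sigmatropic shift) should attack the 1,1-disubstituted alkene at its methyl group (CH3 preferred over the C7 methine) because the C3=C4 alkene is deactivated by its allylic ester, and MnO2 then oxidises the allylic alcohol to the 2-substituted acrolein.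

**Step 14**
Reactants: 21 (5R,7R,10R)-12-oxoeudesma-3,11(13)-dien-15-yl (2Z)-3-{4-[(tert-butyldimethylsilyl)oxy]phenyl}prop-2-enoate
Product: 22 (5R,7R,10R)-15-{[(2Z)-3-{4-[(tert-butyldimethylsilyl)oxy]phenyl}prop-2-enoyl]oxy}eudesma-3,11(13)-dien-12-oic acid
Conditions: NaClO2, NaH2PO4, 2-methyl-2-butene, t-BuOH/H2O, 0 °C to rt
Reagents that add atoms: sodium chlorite, [Na+].[O-]Cl=O
Why: Pinnick oxidation converts the enal into the acrylic acid without touching the alkenes, the hypochlorous acid by-product being trapped by 2-methyl-2-butene.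

**Step 15**
Reactants: 22 (5R,7R,10R)-15-{[(2Z)-3-{4-[(tert-butyldimethylsilyl)oxy]phenyl}prop-2-enoyl]oxy}eudesma-3,11(13)-dien-12-oic acid
Product: 23 (5R,7R,10R)-15-{[(2Z)-3-(4-hydroxyphenyl)prop-2-enoyl]oxy}eudesma-3,11(13)-dien-12-oic acid (CNP0183482.1)
Conditions: HF·pyridine, pyridine, THF, 0 °C, dark
Reagents that add atoms: none
Why: Fluoride cleavage of the aryl silyl ether under acidic, non-basic conditions avoids phenolate-assisted Z to E isomerisation of the coumarate.

**Compound list**

1 | (4R)-limonene 1,2-oxide, (4R)-1-methyl-4-(prop-1-en-2-yl)-7-oxabicyclo[4.1.0]heptane, cis/trans mixture | C=C(C)[C@@H]1CCC2(C)OC2C1 | starting material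
2 | (3R)-6-oxo-3-(prop-1-en-2-yl)heptanal | CC(=C)[C@@H](CC=O)CCC(C)=O | intermediate
3 | (1,3-dioxolan-2-ylmethyl)triphenylphosphonium bromide | [Br-].C1COC(C[P+](c2ccccc2)(c2ccccc2)c2ccccc2)O1 | starting material
4 | (5R)-8-(1,3-dioxolan-2-yl)-5-(prop-1-en-2-yl)oct-7-en-2-one, Z/E mixture | CC(=C)[C@@H](CC=CC1OCCO1)CCC(C)=O | intermediate
5 | 2-(2-bromoethyl)-1,3-dioxolane | BrCCC1OCCO1 | starting material
6 | (6R)-1,9-bis(1,3-dioxolan-2-yl)-3-methyl-6-(prop-1-en-2-yl)non-8-en-3-ol, both C3 epimers | CC(=C)[C@@H](CC=CC1OCCO1)CCC(C)(O)CCC1OCCO1 | intermediate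
7 | methyl (6R)-1,9-bis(1,3-dioxolan-2-yl)-3-methyl-6-(prop-1-en-2-yl)non-8-en-3-yl oxalate | CC(=C)[C@@H](CC=CC1OCCO1)CCC(C)(OC(=O)C(=O)OC)CCC1OCCO1 | intermediate
8 | methyl (2E,5R)-8-methyl-1,11-dioxo-5-(prop-1-en-2-yl)undec-2-en-8-yl oxalate | CC(=C)[C@@H](C/C=C/C=O)CCC(C)(OC(=O)C(=O)OC)CCC=O | intermediate
9 | cesium 2-{[(2E,5R)-8-methyl-1,11-dioxo-5-(prop-1-en-2-yl)undec-2-en-8-yl]oxy}-2-oxoacetate | CC(=C)[C@@H](C/C=C/C=O)CCC(C)(OC(=O)C(=O)[O-])CCC=O.[Cs+] | intermediate
10 | cesium enolate (at C4–C15) of the ring B cyclohexane dialdehyde; C10 methyl cis to the C5 side chain and to the C7 isopropenyl group, 3-oxopropyl arm trans to both | CC(=C)[C@@H]1CC[C@@](C)(CCC=O)[C@H](C=C[O-])C1.[Cs+] | intermediate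
11 | (5S,7R,10S)-3-hydroxyeudesm-11(13)-en-15-al; trans-decalin (5α-H, 10β-methyl, 7β-isopropenyl), C3/C4 epimers | CC(=C)[C@@H]1CC[C@@]2(C)CCC(O)C(C=O)[C@@H]2C1 | intermediate
12 | (5S,7R,10S)-3-(methylsulfonyloxy)eudesm-11(13)-en-15-al, C3/C4 epimers | CC(=C)[C@@H]1CC[C@@]2(C)CCC(OS(C)(=O)=O)C(C=O)[C@@H]2C1 | intermediate
13 | (5R,7R,10R)-eudesma-3,11(13)-dien-15-al | CC(=C)[C@@H]1CC[C@@]2(C)CCC=C(C=O)[C@@H]2C1 | intermediate
14 | (5R,7R,10R)-eudesma-3,11(13)-dien-15-ol | CC(=C)[C@@H]1CC[C@@]2(C)CCC=C(CO)[C@@H]2C1 | intermediate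
15 | methyl 2-[bis(2,2,2-trifluoroethoxy)phosphoryl]acetate | COC(=O)CP(=O)(OCC(F)(F)F)OCC(F)(F)F | starting material
16 | 2-[bis(2,2,2-trifluoroethoxy)phosphoryl]acetic acid | OC(=O)CP(=O)(OCC(F)(F)F)OCC(F)(F)F | intermediate
17 | (5R,7R,10R)-eudesma-3,11(13)-dien-15-yl 2-[bis(2,2,2-trifluoroethoxy)phosphoryl]acetate | CC(=C)[C@@H]1CC[C@@]2(C)CCC=C(COC(=O)CP(=O)(OCC(F)(F)F)OCC(F)(F)F)[C@@H]2C1 | intermediate
18 | 4-[(tert-butyldimethylsilyl)oxy]benzaldehyde | CC(C)(C)[Si](C)(C)Oc1ccc(C=O)cc1 | starting material
19 | (5R,7R,10R)-eudesma-3,11(13)-dien-15-yl (2Z)-3-{4-[(tert-butyldimethylsilyl)oxy]phenyl}prop-2-enoate | CC(=C)[C@@H]1CC[C@@]2(C)CCC=C(COC(=O)/C=C\c3ccc(O[Si](C)(C)C(C)(C)C)cc3)[C@@H]2C1 | intermediate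
20 | (5R,7R,10R)-12-hydroxyeudesma-3,11(13)-dien-15-yl (2Z)-3-{4-[(tert-butyldimethylsilyl)oxy]phenyl}prop-2-enoate | C=C(CO)[C@@H]1CC[C@@]2(C)CCC=C(COC(=O)/C=C\c3ccc(O[Si](C)(C)C(C)(C)C)cc3)[C@@H]2C1 | intermediate
21 | (5R,7R,10R)-12-oxoeudesma-3,11(13)-dien-15-yl (2Z)-3-{4-[(tert-butyldimethylsilyl)oxy]phenyl}prop-2-enoate | C=C(C=O)[C@@H]1CC[C@@]2(C)CCC=C(COC(=O)/C=C\c3ccc(O[Si](C)(C)C(C)(C)C)cc3)[C@@H]2C1 | intermediate
22 | (5R,7R,10R)-15-{[(2Z)-3-{4-[(tert-butyldimethylsilyl)oxy]phenyl}prop-2-enoyl]oxy}eudesma-3,11(13)-dien-12-oic acid | C=C(C(=O)O)[C@@H]1CC[C@@]2(C)CCC=C(COC(=O)/C=C\c3ccc(O[Si](C)(C)C(C)(C)C)cc3)[C@@H]2C1 | intermediate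
23 | (5R,7R,10R)-15-{[(2Z)-3-(4-hydroxyphenyl)prop-2-enoyl]oxy}eudesma-3,11(13)-dien-12-oic acid | C=C(C(=O)O)[C@@H]1CC[C@@]2(C)CCC=C(COC(=O)/C=C\c3ccc(O)cc3)[C@@H]2C1 | target

**Step count and risks**

Total step count: 15 (14 on the main line plus step 10, which prepares reagent 16).
Longest linear sequence: 14 steps (steps 1–9 and 11–15) from 1.

Steps most likely to fail:

1. Step 7 (Proposed new method). Two processes threaten it: protonation of enolate 10 before the aldol closure, which leaves an uncyclised dialdehyde that cannot be closed regioselectively, and weak face discrimination at the planar C10 radical, which would give the cis-decalin series alongside the desired one. The fallback uses known reactions only, sets out from 7 and comes back at 13. The allylic dioxolane of 7 alone is hydrolysed (PPTS, wet acetone, rt) to the enal mono-acetal F1, and CsOH converts this into the cesium oxalate F2. The established oxalate photoredox Giese cyclisation with water as proton source ([Ir(dF(CF3)ppy)2(dtbbpy)]PF6, DME/DMF, H2O, blue LEDs, 60 °C) should then give the ring B aldehyde F3 with the C3 dioxolane intact, and C10 epimers can be separated at this stage. TMSCl, NaI and Et3N give the silyl enol ether F4, catalytic TMSOTf (CH2Cl2, −78 °C) closes ring A by the silyl enol ether–acetal (Mukaiyama-type) aldol reaction to the 2-hydroxyethyl ether F5, and DBU eliminates ethylene glycol to give 13.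

2. Step 13. The risks are ene oxidation at the ring alkene (allylic positions C2 and C5) competing with the isopropenyl group, and selenium-promoted Z to E isomerisation of the coumarate. The fallback sets out from 13 and comes back at 20. The allylic oxidation is moved to enal 13, where conjugation with the aldehyde deactivates the C3=C4 alkene. SeO2/t-BuOOH gives the 12-hydroxy enal F6, TESCl/imidazole gives the triethylsilyl ether F7, and Luche reduction (NaBH4, CeCl3·7H2O) gives the C15 alcohol F8. DCC/DMAP with 16 gives the phosphonoacetate F9, and Still–Gennari olefination with 18 gives the Z-coumarate F10. PPTS in MeOH then removes only the alkyl triethylsilyl ether and gives 20, which MnO2 oxidises to 21 as in the second half of step 13.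

3. Step 2. The risk is enolisation of the 1,6-keto-aldehyde 2 by the basic, slowly reacting acetal ylide, followed by intramolecular aldol condensation to a cyclopentene carbaldehyde. The fallback sets out from 2 and comes back at 4. The neutral stabilised ylide (triphenylphosphoranylidene)acetaldehyde (toluene, 80 °C) gives the E keto-enal F11 chemoselectively at the aldehyde. The enal carbonyl alone is then acetalised with 1,2-bis(trimethylsilyloxy)ethane and catalytic TMSOTf (CH2Cl2, −78 °C) to give 4 as its E isomer.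

**Further compounds**

F1 | step 7 | methyl (2E,5R)-10-(1,3-dioxolan-2-yl)-8-methyl-1-oxo-5-(prop-1-en-2-yl)dec-2-en-8-yl oxalate | CC(=C)[C@@H](C/C=C/C=O)CCC(C)(OC(=O)C(=O)OC)CCC1OCCO1
F2 | step 7 | cesium 2-{[(2E,5R)-10-(1,3-dioxolan-2-yl)-8-methyl-1-oxo-5-(prop-1-en-2-yl)dec-2-en-8-yl]oxy}-2-oxoacetate | CC(=C)[C@@H](C/C=C/C=O)CCC(C)(OC(=O)C(=O)[O-])CCC1OCCO1.[Cs+]
F3 | step 7 | 2-{2-[2-(1,3-dioxolan-2-yl)ethyl]-2-methyl-5-(prop-1-en-2-yl)cyclohexyl}acetaldehyde, ring B aldehyde with the configuration of 10 | CC(=C)[C@@H]1CC[C@@](C)(CCC2OCCO2)[C@H](CC=O)C1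
F4 | step 7 | trimethylsilyl enol ether of F3 | CC(=C)[C@@H]1CC[C@@](C)(CCC2OCCO2)[C@H](C=CO[Si](C)(C)C)C1
F5 | step 7 | (5S,7R,10S)-3-(2-hydroxyethoxy)eudesm-11(13)-en-15-al, C3/C4 epimers | CC(=C)[C@@H]1CC[C@@]2(C)CCC(OCCO)C(C=O)[C@@H]2C1
F6 | step 13 | (5R,7R,10R)-12-hydroxyeudesma-3,11(13)-dien-15-al | C=C(CO)[C@@H]1CC[C@@]2(C)CCC=C(C=O)[C@@H]2C1
F7 | step 13 | (5R,7R,10R)-12-(triethylsilyloxy)eudesma-3,11(13)-dien-15-al | C=C(CO[Si](CC)(CC)CC)[C@@H]1CC[C@@]2(C)CCC=C(C=O)[C@@H]2C1
F8 | step 13 | (5R,7R,10R)-12-(triethylsilyloxy)eudesma-3,11(13)-dien-15-ol | C=C(CO[Si](CC)(CC)CC)[C@@H]1CC[C@@]2(C)CCC=C(CO)[C@@H]2C1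
F9 | step 13 | (5R,7R,10R)-12-(triethylsilyloxy)eudesma-3,11(13)-dien-15-yl 2-[bis(2,2,2-trifluoroethoxy)phosphoryl]acetate | C=C(CO[Si](CC)(CC)CC)[C@@H]1CC[C@@]2(C)CCC=C(COC(=O)CP(=O)(OCC(F)(F)F)OCC(F)(F)F)[C@@H]2C1
F10 | step 13 | (5R,7R,10R)-12-(triethylsilyloxy)eudesma-3,11(13)-dien-15-yl (2Z)-3-{4-[(tert-butyldimethylsilyl)oxy]phenyl}prop-2-enoate | C=C(CO[Si](CC)(CC)CC)[C@@H]1CC[C@@]2(C)CCC=C(COC(=O)/C=C\c3ccc(O[Si](C)(C)C(C)(C)C)cc3)[C@@H]2C1
F11 | step 2 | (2E,5R)-8-oxo-5-(prop-1-en-2-yl)non-2-enal | CC(=C)[C@@H](C/C=C/C=O)CCC(C)=O
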